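**Plan**

1. Numbering: each ring is a curcuphenol unit (C1 OH, C2 side chain with stereocentre C7, C5 CH3, chain C8–C11). Ring A is unprimed and ring B is primed.
2. Cut 1 is the biaryl bond C4–C6′. It links the carbon para to the OH of ring A with the only free carbon ortho to the OH of ring B. These carbons carry phenoxyl spin or phenol-ether nucleophilicity, and the bond joins two copies of one (S)-monomer. It is therefore made as the presumed biosynthesis makes it, by oxidative phenol coupling, here at an anode.
3. Helpers for that event: Br on C4′ blocks the para carbon of ring B. Si(i-Pr)3 on the oxygen of ring A makes that partner harder to oxidise and shields C6. Both partners come from one intermediate (9), and both helpers leave in steps 10 and 11.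
4. Cut 2 (inside 9) is C9–C10 (primary iodide + 2-methylprop-1-enyl Grignard reagent). Cut 3 leads back to 4,7-dimethylcoumarin, whose lactone ring is a temporary ring holding O, C7, C8 and C9.
5. Forward order: reduce the coumarin, open the lactone, brominate, silylate, iodinate, extend the chain, split 9 into 11 and 12, couple, debrominate, desilylate. No ring of the target has to be built.
6. Stereochemistry: C7 is set once, by ligand-controlled CuH conjugate reduction (step 1). C7 and C7′ of the target are that same centre used twice, and it never sits next to an acidifying group afterwards.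

Key step: step 9

Assumption (axis): the target SMILES gives no configuration for the C4–C6′ axis (ortho groups CH3, OH, CH3), so the axis is not controlled and both rotamers count as the target.
Assumption (step 1): the (R)-ligand is assigned by analogy with other 4-substituted coumarins; the sense is to be checked on a sample of 11 desilylated to (S)-(+)-curcuphenol, and the (S)-ligand is taken if it proves opposite.

**Step 1**
Reactants: 1 4,7-dimethylcoumarin
Product: 2 (S)-4,7-dimethylchroman-2-one
Conditions: Cu(OAc)2·H2O (3 mol %), (R)-DTBM-SEGPHOS (3 mol %), (EtO)2MeSiH (1.5 equiv), t-BuOH (1.5 equiv), toluene, 0 °C to rt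
Reagents that add atoms: none
Why: Copper hydride-catalysed asymmetric conjugate reduction of a β,β-disubstituted unsaturated lactone: the bulky bisphosphine lets Cu–H reach only one face of the flat coumarin at C4 (= C7 of the monomer), which sets the (S)-centre, and any over-reduction to the lactol does no harm because step 2 takes lactone and lactol alike to 3.

**Step 2**
Reactants: 2 (S)-4,7-dimethylchroman-2-one
Product: 3 (S)-2-(4-hydroxybutan-2-yl)-5-methylphenol
Conditions: LiAlH4, THF, 0 °C to rt; aq. work-up
Reagents that add atoms: none
Why: Hydride reduction of an aryl lactone to phenol plus primary alcohol; the stereocentre is β to the carbonyl group and cannot epimerise.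

**Step 3**
Reactants: 3 (S)-2-(4-hydroxybutan-2-yl)-5-methylphenol
Product: 4 (S)-4-bromo-2-(4-hydroxybutan-2-yl)-5-methylphenol
Conditions: NBS (1.0 equiv), MeCN, −20 to 0 °C
Reagents that add atoms: N-bromosuccinimide, O=C1CCC(=O)N1Br
Why: Electrophilic aromatic bromination under the para direction of the free OH: C4 is para to OH and ortho to CH3, C6 is wedged between OH and CH3, and the halogen goes in before any alkene is present; a recrystallisation of 4 could raise the enantiomeric purity at this point.

**Step 4**
Reactants: 4 (S)-4-bromo-2-(4-hydroxybutan-2-yl)-5-methylphenol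
Product: 6 (S)-3-[5-bromo-4-methyl-2-(triisopropylsilyloxy)phenyl]butan-1-ol, via sodium phenoxide 5 (not isolated)
Conditions: NaH (1.0 equiv), THF, 0 °C; then TIPSCl (1.05 equiv), 0 °C to rt
Reagents that add atoms: triisopropylsilyl chloride, CC(C)[Si](Cl)(C(C)C)C(C)C
Why: Chemoselective O-silylation by way of the phenoxide: one equivalent of NaH removes only the far more acidic phenolic proton, and phenoxide 5 should outrun the neutral primary alcohol in the attack on TIPSCl.

**Step 5**
Reactants: 6 (S)-3-[5-bromo-4-methyl-2-(triisopropylsilyloxy)phenyl]butan-1-ol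
Product: 7 (S)-[4-bromo-2-(4-iodobutan-2-yl)-5-methylphenoxy]triisopropylsilane
Conditions: I2, PPh3, imidazole, CH2Cl2, 0 °C to rt
Reagents that add atoms: iodine, [I][I]
Why: Appel iodination of the primary alcohol under near-neutral conditions that leave aryl bromide and aryl silyl ether alone; with the phenol oxygen capped, ring closure of the iodide to a chroman is ruled out.

**Step 6**
Reactants: 7 (S)-[4-bromo-2-(4-iodobutan-2-yl)-5-methylphenoxy]triisopropylsilane; 8 2-methylprop-1-enylmagnesium bromide
Product: 9 (S)-[4-bromo-5-methyl-2-(6-methylhept-5-en-2-yl)phenoxy]triisopropylsilane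
Conditions: 8 (2 equiv), Li2CuCl4 (5 mol %), THF, −20 °C to rt
Reagents that add atoms: 2-methylprop-1-enylmagnesium bromide (compound 8), CC(C)=C[Mg]Br
Why: Copper-catalysed sp3–sp2 cross-coupling of a primary alkyl iodide with an alkenyl Grignard reagent (Kochi-type coupling), a standard way to the 4-methylpent-3-enyl chain of bisabolanes; aryl bromide and silyl ether are inert at these temperatures and C7 is not touched.

**Step 7**
Reactants: 9 (S)-[4-bromo-5-methyl-2-(6-methylhept-5-en-2-yl)phenoxy]triisopropylsilane (about three quarters of the material)
Product: 11 (S)-triisopropyl[5-methyl-2-(6-methylhept-5-en-2-yl)phenoxy]silane, via aryllithium 10 (not isolated)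
Conditions: n-BuLi (1.1 equiv), THF, −78 °C; then H2O
Reagents that add atoms: none
Why: Bromine–lithium exchange followed by protonation; the exchange is far faster at −78 °C than any attack on silicon or any allylic deprotonation, and the carbanion para to the silyloxy group has no path for silyl migration.

**Step 8**
Reactants: 9 (S)-[4-bromo-5-methyl-2-(6-methylhept-5-en-2-yl)phenoxy]triisopropylsilane (the remaining quarter)
Product: 12 (S)-4-bromo-5-methyl-2-(6-methylhept-5-en-2-yl)phenol
Conditions: TBAF, AcOH (1.2 equiv each), THF, 0 °C
Reagents that add atoms: none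
Why: Fluoride-induced cleavage of the aryl silyl ether, buffered with AcOH so that no free phenoxide is exposed; alkene and aryl bromide are untouched.

**Step 9**
Reactants: 12 (S)-4-bromo-5-methyl-2-(6-methylhept-5-en-2-yl)phenol; 11 (S)-triisopropyl[5-methyl-2-(6-methylhept-5-en-2-yl)phenoxy]silane (3 equiv, excess to be recovered)
Product: 14 bromo silyl biaryl [ring A: O-TIPS-(S)-curcuphenol bonded at C4; ring B: 4′-bromo-(S)-curcuphenol bonded at C6′], via phenoxyl radical 13 (not isolated)
Conditions: undivided cell, BDD anode, BDD cathode, constant current 2.8 mA cm−2, 2.0 F per mol of 12, Bu3MeN(O3SOMe) 0.09 M, HFIP, 30 °C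
Reagents that add atoms: none
Why: At the BDD anode the free phenol 12, which has the lower oxidation potential of the two partners, should lose one electron and one proton to give the HFIP-solvated phenoxyl radical 13 (spin on O, C2′, C4′ and C6′); arene 11 attacks C6′ through its C4, loss of a second electron and a proton followed by tautomerisation of the dienone restores both aromatic rings, and the cathode turns the protons into H2. The closest known reaction type is the anodic dehydrogenative phenol–arene cross-coupling at boron-doped diamond in HFIP, which has been run with silyl-protected phenols as the arene partner, and it is the electrochemical copy of the presumed biosynthetic coupling of two curcuphenol units. No ring is closed and no stereocentre is formed: the two benzylic (S)-centres are spectators and the new axis (ortho groups CH3, OH, CH3) is left uncontrolled. The step needs cross- over homo-coupling, C–C over C–O coupling, C6′ on ring B and C4 on ring A. In 13 C2′ bears the side chain and C4′ the bromine, so C6′ is the only spin-bearing carbon that can lose a proton after bond formation, and homo-coupling of 12 would have to build a biaryl with four ortho groups; in 11 the OSi(i-Pr)3 group lifts the oxidation potential above that of 12, shields C6 and leaves C4 (para to O, ortho to CH3) as the only activated open carbon. HFIP hydrogen-bonds to the phenoxyl oxygen and so disfavours C–O coupling, the trisubstituted alkenes are oxidised only at a clearly higher potential than 12, the undivided cell keeps acid from building up, and 14 has no free ortho or para carbon on its phenol ring, which guards it against further coupling.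

**Step 10**
Reactants: 14 bromo silyl biaryl
Product: 16 silyl biaryl [ring A: O-TIPS-(S)-curcuphenol bonded at C4; ring B: (S)-curcuphenol bonded at C6′], via dilithio species 15 (not isolated)
Conditions: t-BuLi (3.3 equiv), THF, −78 °C; then H2O
Reagents that add atoms: none
Why: Deprotonation of the phenol followed by bromine–lithium exchange and protonation: the first equivalent of t-BuLi gives the lithium phenoxide, the second exchanges C4′–Br, the third destroys t-BuBr, and alkenes, silyl ether and both stereocentres are inert at −78 °C.

**Step 11**
Reactants: 16 silyl biaryl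
Product: 17 4-[2-hydroxy-6-methyl-3-((S)-6-methylhept-5-en-2-yl)phenyl]-5-methyl-2-((S)-6-methylhept-5-en-2-yl)phenol (target)
Conditions: TBAF, AcOH (1.5 equiv each), THF, 0 °C to rt
Reagents that add atoms: none
Why: Fluoride-induced desilylation of the remaining aryl silyl ether under AcOH buffering, which frees the second phenol without touching alkenes or stereocentres.

**Compound list**

1 | 4,7-dimethylcoumarin | Cc1ccc2c(C)cc(=O)oc2c1 | starting material
2 | (S)-4,7-dimethylchroman-2-one | C[C@H]1CC(=O)Oc2cc(C)ccc12 | intermediate
3 | (S)-2-(4-hydroxybutan-2-yl)-5-methylphenol | OCC[C@H](C)c1ccc(C)cc1O | intermediate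
4 | (S)-4-bromo-2-(4-hydroxybutan-2-yl)-5-methylphenol | OCC[C@H](C)c1cc(Br)c(C)cc1O | intermediate
5 | sodium phenoxide of 4 (not isolated) | OCC[C@H](C)c1cc(Br)c(C)cc1[O-].[Na+] | intermediate
6 | (S)-3-[5-bromo-4-methyl-2-(triisopropylsilyloxy)phenyl]butan-1-ol | OCC[C@H](C)c1cc(Br)c(C)cc1O[Si](C(C)C)(C(C)C)C(C)C | intermediate
7 | (S)-[4-bromo-2-(4-iodobutan-2-yl)-5-methylphenoxy]triisopropylsilane | ICC[C@H](C)c1cc(Br)c(C)cc1O[Si](C(C)C)(C(C)C)C(C)C | intermediate
8 | 2-methylprop-1-enylmagnesium bromide | CC(C)=C[Mg]Br | starting material
9 | (S)-[4-bromo-5-methyl-2-(6-methylhept-5-en-2-yl)phenoxy]triisopropylsilane | CC(C)=CCC[C@H](C)c1cc(Br)c(C)cc1O[Si](C(C)C)(C(C)C)C(C)C | intermediate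
10 | C4-aryllithium from 9 (not isolated) | CC(C)=CCC[C@H](C)c1cc([Li])c(C)cc1O[Si](C(C)C)(C(C)C)C(C)C | intermediate
11 | (S)-triisopropyl[5-methyl-2-(6-methylhept-5-en-2-yl)phenoxy]silane | CC(C)=CCC[C@H](C)c1ccc(C)cc1O[Si](C(C)C)(C(C)C)C(C)C | intermediate
12 | (S)-4-bromo-5-methyl-2-(6-methylhept-5-en-2-yl)phenol | CC(C)=CCC[C@H](C)c1cc(Br)c(C)cc1O | intermediate
13 | phenoxyl radical of 12 (not isolated) | CC(C)=CCC[C@H](C)c1cc(Br)c(C)cc1[O] | intermediate
14 | bromo silyl biaryl (C4–C6′ bond, Br on C4′, OTIPS on ring A, both C7 (S)) | CC(C)=CCC[C@H](C)c1cc(-c2c(C)c(Br)cc([C@@H](C)CCC=C(C)C)c2O)c(C)cc1O[Si](C(C)C)(C(C)C)C(C)C | intermediate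
15 | dilithio species from 14 (OLi on C1′, Li on C4′; not isolated) | CC(C)=CCC[C@H](C)c1cc(-c2c(C)c([Li])cc([C@@H](C)CCC=C(C)C)c2O[Li])c(C)cc1O[Si](C(C)C)(C(C)C)C(C)C | intermediate
16 | silyl biaryl (C4–C6′ bond, OTIPS on ring A, free OH on ring B, both C7 (S)) | CC(C)=CCC[C@H](C)c1cc(-c2c(C)ccc([C@@H](C)CCC=C(C)C)c2O)c(C)cc1O[Si](C(C)C)(C(C)C)C(C)C | intermediate
17 | 4-[2-hydroxy-6-methyl-3-((S)-6-methylhept-5-en-2-yl)phenyl]-5-methyl-2-((S)-6-methylhept-5-en-2-yl)phenol | CC(C)=CCC[C@H](C)c1cc(-c2c(C)ccc([C@@H](C)CCC=C(C)C)c2O)c(C)cc1O | target

**Step count**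

Total step count: 11.
Longest linear sequence: 10 (steps 1–6, then 7 or 8, then 9, 10, 11).

**Steps most likely to fail**

**Step 9.**
- What may go wrong: attack at the hindered C6′ may be slow, so that 13 is lost to over-oxidation or C–O coupling. The trisubstituted alkenes may be drawn in by oxidation or by trapping of cationic intermediates. The excess of 11 may not suffice to suppress homo-coupling.
- Fallback: the dehydrogenative coupling is replaced by a Negishi coupling in which a metal and a halogen fix both sites. It sets out from 11 and 9.
- Compound 11 is desilylated (TBAF, AcOH, THF) to (S)-curcuphenol F1, which is capped (MOMCl, i-Pr2NEt, CH2Cl2) as its methoxymethyl ether F2.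
- Directed ortho-lithiation (n-BuLi, TMEDA, Et2O, 0 °C) can occur only at C6, the single carbon ortho to the OMOM group, and gives the aryllithium F3. ZnCl2 turns it into the arylzinc chloride F4.
- Coupling with bromide 9 (Pd2(dba)3, SPhos, THF, 60 °C) should give the doubly protected biaryl F5.
- ZnBr2 and n-PrSH (CH2Cl2, 0 °C) remove the MOM group. The route is rejoined at 16, before step 11.

**Step 1.**
- What may go wrong: facial selectivity may be poor because the 4-substituent is only a methyl group. The tetrasubstituted β-carbon may stall the reduction. The sense of induction may be opposite to the one assumed.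
- Fallback: asymmetric catalysis is replaced by a resolution that sets out from 1.
- Hydrogenation (H2, Pd/C, EtOAc, 50 °C) gives the racemic lactone F6.
- Aminolysis with (S)-1-phenylethylamine (toluene, 80 °C) opens it to two diastereomeric hydroxy amides, the (S,S)-amide F7 and the (R,S)-amide F8. These are separated by crystallisation or chromatography.
- Heating F7 with p-TsOH in toluene closes the lactone again through the neighbouring phenol. The route is rejoined at 2.

**Step 10.**
- What may go wrong: exchange may be incomplete on the electron-rich, hindered lithium phenoxide. The excess t-BuLi may deprotonate benzylic or allylic positions.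
- Fallback: the order of helper removal is reversed and the halogen is taken off by catalytic hydride transfer instead of by a carbanion. It sets out from 14.
- TBAF and AcOH (THF) give the bromo bisphenol F9.
- PdCl2(dppf) (5 mol %), NaBH4 and TMEDA (THF, rt) should replace Br by H. The route is rejoined at the target 17.

**Further compounds**

F1 | step 9 | (S)-curcuphenol, (S)-5-methyl-2-(6-methylhept-5-en-2-yl)phenol | CC(C)=CCC[C@H](C)c1ccc(C)cc1O
F2 | step 9 | (S)-curcuphenol methoxymethyl ether | CC(C)=CCC[C@H](C)c1ccc(C)cc1OCOC
F3 | step 9 | C6-aryllithium of F2 | CC(C)=CCC[C@H](C)c1ccc(C)c([Li])c1OCOC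
F4 | step 9 | C6-arylzinc chloride of F2 | CC(C)=CCC[C@H](C)c1ccc(C)c([Zn]Cl)c1OCOC
F5 | step 9 | biaryl with OTIPS on ring A and OMOM on ring B | CC(C)=CCC[C@H](C)c1cc(-c2c(C)ccc([C@@H](C)CCC=C(C)C)c2OCOC)c(C)cc1O[Si](C(C)C)(C(C)C)C(C)C
F6 | step 1 | racemic 4,7-dimethylchroman-2-one | CC1CC(=O)Oc2cc(C)ccc12
F7 | step 1 | (S)-3-(2-hydroxy-4-methylphenyl)-N-[(S)-1-phenylethyl]butanamide | C[C@@H](CC(=O)N[C@@H](C)c1ccccc1)c1ccc(C)cc1O
F8 | step 1 | (R)-3-(2-hydroxy-4-methylphenyl)-N-[(S)-1-phenylethyl]butanamide | C[C@H](CC(=O)N[C@@H](C)c1ccccc1)c1ccc(C)cc1O
F9 | step 10 | 4′-bromo bisphenol (target with Br on C4′) | CC(C)=CCC[C@H](C)c1cc(-c2c(C)c(Br)cc([C@@H](C)CCC=C(C)C)c2O)c(C)cc1O
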